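**Plan**
1. The target is read as an all-cis 2,6-diaryl-3,7-dioxabicyclo[3.3.0]octane (ring A = C1–C2–O3–C4–C5, ring B = C5–C6–O7–C8–C1; H-1, H-2, H-5, H-6 all syn, both aryls endo, all four centres S). Its C6 aryl is a (2S,3S)-cis-2-aryl-3-hydroxymethyl-7-methoxy-2,3-dihydrobenzofuran.
2. Cuts: C4–H (acetal reduction), then C5–C6 together with ring B, which divides the target into dihydrofuranylmethanol 10 (ring A) and benzofuran aldehyde acetal 17. Compound 17 is cut at benzofuran C2–C3 (carbenoid C–H insertion); 10 is cut at C1–C2 (anti-aldol) and at the C4=C5 enol ether (lactol dehydration).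
3. Enabling feature: C5 is the nucleophilic β-carbon of the ring A enol ether O3–C4=C5. C6 is an acetal carbon on O7 that ionises easily because its aryl ring carries the para benzofuran oxygen. The O7–C8–C1 tether holds the cation over one face of ring A, so ring B and the C5/C6 configuration arise from one ionisation.
4. Forward order: ring A (aldol, alkene cleavage to the lactol, dehydration); benzofuran ring (Mitsunobu ether, diazo coupling, C–H insertion); ring B (key cyclisation, which is also the fragment union); C4 deoxygenation; one hydride step that frees both phenols and the CH2OH.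
5. Stereochemistry: C1/C2 from the oxazolidinone-controlled anti-aldol; benzofuran C2/C3 from the chiral dirhodium catalyst; C5/C6 from the cis template in the key step, where both epimers of the mixed acetal converge on one oxocarbenium ion.
6. Pivalates on both phenols and the ester at benzofuran C3 make the benzylic C–O bonds less prone to ionise, which protects the kinetically formed all-cis array until the last step.

Key step: step 12

Assumption: the sense of induction of the (S)-oxazolidinone in the magnesium anti-aldol (2R,3S adduct) and of Rh2(R-PTTL)4 in the insertion (2S benzofuran series) is taken by analogy with the parent substrates; the mirror-image auxiliary or catalyst would be used if a model run showed the opposite sense.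

**Route**

Step 1
Reactants: 1 vanillin
Product: 2 4-formyl-2-methoxyphenyl 2,2-dimethylpropanoate (vanillin pivalate)
Conditions: PivCl, Et3N, DMAP (cat.), CH2Cl2, 0 °C to rt
Reagents that add atoms: pivaloyl chloride CC(C)(C)C(Cl)=O
Why: Phenol O-acylation should proceed cleanly and installs an electron-poor protecting group that survives every later step and falls to hydride at the end.

Step 2
Reactants: 3 (4S)-4-benzyl-1,3-oxazolidin-2-one; 4 pent-4-enoyl chloride
Product: 5 (4S)-4-benzyl-3-(pent-4-enoyl)-1,3-oxazolidin-2-one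
Conditions: n-BuLi, THF, -78 °C; then 4, -78 to 0 °C
Reagents that add atoms: none
Why: N-acylation of the lithiated oxazolidinone is the standard entry to the chiral imide.

Step 3
Reactants: 5 (4S)-4-benzyl-3-(pent-4-enoyl)-1,3-oxazolidin-2-one; 2 vanillin pivalate
Product: 7 anti-aldol adduct 4-[(1S,2R)-2-{[(4S)-4-benzyl-2-oxo-1,3-oxazolidin-3-yl]carbonyl}-1-hydroxypent-4-en-1-yl]-2-methoxyphenyl 2,2-dimethylpropanoate, via trimethylsilyl ether 6 (not isolated)
Conditions: MgCl2 (0.2 equiv), Et3N, TMSCl, EtOAc, rt; then TFA (cat.), MeOH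
Reagents that add atoms: none
Why: In this magnesium-halide-catalysed anti-aldol of an N-acyloxazolidinone, the chelated (Z)-magnesium enolate should be attacked on the face opposite the benzyl group (alpha carbon R) through a boat-like transition state that gives the anti relation (carbinol carbon S), while silylation in the flask drives the reversible addition forward.

Step 4
Reactants: 7 anti-aldol adduct
Product: 8 lactol 4-[(2S,3R,5RS)-3-{[(4S)-4-benzyl-2-oxo-1,3-oxazolidin-3-yl]carbonyl}-5-hydroxyoxolan-2-yl]-2-methoxyphenyl 2,2-dimethylpropanoate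
Conditions: OsO4 (2 mol%), NaIO4 (4 equiv), 2,6-lutidine, dioxane/H2O (3:1), rt
Reagents that add atoms: osmium tetroxide O=[Os](=O)(=O)=O; sodium periodate [Na+].[O-]I(=O)(=O)=O
Why: Lemieux–Johnson cleavage of the terminal alkene should give a gamma-hydroxy aldehyde that closes at once onto the benzylic hydroxyl to form ring A as a lactol, whose anomeric centre is of no consequence.

Step 5
Reactants: 8 lactol
Product: 9 4-[(2S,3R)-3-{[(4S)-4-benzyl-2-oxo-1,3-oxazolidin-3-yl]carbonyl}-2,3-dihydrofuran-2-yl]-2-methoxyphenyl 2,2-dimethylpropanoate (2,3-cis)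
Conditions: MsCl, Et3N, CH2Cl2, -40 °C to rt
Reagents that add atoms: none
Why: Anomeric mesylation followed by base-induced loss of methanesulfonate (the lactol dehydration used for furanoid glycals) should install the O3–C4=C5 enol ether, and allylic strain in the imide should shield the C3 hydrogen from enolisation.

Step 6
Reactants: 9 dihydrofuranyl imide
Product: 10 4-[(2S,3S)-3-(hydroxymethyl)-2,3-dihydrofuran-2-yl]-2-methoxyphenyl 2,2-dimethylpropanoate (2,3-cis; fragment 1)
Conditions: NaBH4, THF/H2O (4:1), 0 °C to rt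
Reagents that add atoms: none
Why: Borohydride reductive cleavage of the N-acyloxazolidinone should give the primary alcohol and return the auxiliary without touching the enol ether, the hindered aryl pivalate or the two stereocentres.

Step 7
Reactants: 2 vanillin pivalate
Product: 11 4-(hydroxymethyl)-2-methoxyphenyl 2,2-dimethylpropanoate
Conditions: NaBH4, MeOH/THF, 0 °C
Reagents that add atoms: none
Why: Chemoselective borohydride reduction of the aldehyde in the presence of the hindered aryl ester is routine.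

Step 8
Reactants: 11 4-(hydroxymethyl)-2-methoxyphenyl 2,2-dimethylpropanoate; 12 5-iodovanillin
Product: 13 4-[(4-formyl-2-iodo-6-methoxyphenoxy)methyl]-2-methoxyphenyl 2,2-dimethylpropanoate
Conditions: PPh3, DIAD, THF, 0 °C to rt
Reagents that add atoms: none
Why: Mitsunobu etherification should work because the para-formyl phenol is acidic and the primary benzylic alcohol is activated without any base that could cleave the aryl ester.

Step 9
Reactants: 13 aryl benzyl ether aldehyde
Product: 14 4-{[4-(dimethoxymethyl)-2-iodo-6-methoxyphenoxy]methyl}-2-methoxyphenyl 2,2-dimethylpropanoate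
Conditions: HC(OMe)3, PPTS (cat.), MeOH, rt
Reagents that add atoms: trimethyl orthoformate COC(OC)OC; methanol CO
Why: Acid-catalysed acetalisation with orthoformate as water scavenger masks the aldehyde for the diazo chemistry and at the same time creates the acetal needed in the key step.

Step 10
Reactants: 14 iodoaryl dimethyl acetal; 15 ethyl diazoacetate
Product: 16 ethyl 2-diazo-2-[5-(dimethoxymethyl)-3-methoxy-2-({3-methoxy-4-[(2,2-dimethylpropanoyl)oxy]phenyl}methoxy)phenyl]acetate
Conditions: Pd(PPh3)4 (5 mol%), Ag2CO3 (0.5 equiv), Et3N, toluene, rt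
Reagents that add atoms: none
Why: Palladium-catalysed cross-coupling of an aryl iodide with the C–H bond of ethyl diazoacetate (oxidative addition to zerovalent palladium, base-assisted palladation of the diazo ester, reductive elimination) should give the aryldiazoacetate directly with the diazo group intact.

Step 11
Reactants: 16 aryldiazoacetate
Product: 17 ethyl (2S,3R)-5-(dimethoxymethyl)-7-methoxy-2-{3-methoxy-4-[(2,2-dimethylpropanoyl)oxy]phenyl}-2,3-dihydro-1-benzofuran-3-carboxylate (2,3-cis; fragment 2)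
Conditions: Rh2(R-PTTL)4 (2 mol%), toluene, -60 °C
Reagents that add atoms: none
Why: Intramolecular 1,5 C–H insertion of the divalent rhodium carbenoid into the benzylic ether methylene should close the dihydrobenzofuran, with the chiral phthaloyl-tert-leucinate ligands setting both new centres (kinetic cis relation, absolute sense from the catalyst).

Step 12
Reactants: 10 dihydrofuranylmethanol (fragment 1); 17 benzofuran aldehyde dimethyl acetal (fragment 2)
Product: 19 furofuranyl methyl acetal ethyl (2S,3R)-7-methoxy-5-{(1S,2S,4RS,5R,6S)-4-methoxy-2-[3-methoxy-4-(pivaloyloxy)phenyl]-3,7-dioxabicyclo[3.3.0]octan-6-yl}-2-[3-methoxy-4-(pivaloyloxy)phenyl]-2,3-dihydro-1-benzofuran-3-carboxylate, via mixed methyl acetal 18 (not isolated)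
Conditions: TMSOTf (0.2 equiv), CH2Cl2, -78 °C; pyridine quench at -78 °C
Reagents that add atoms: none
Why: TMSOTf-promoted exchange puts the hydroxyl of 10 on the acetal carbon of 17 (mixed acetal 18, both epimers), loss of methoxide gives an (E)-aryl oxocarbenium ion on O7, the enol ether carbon C5 of ring A attacks C6, and the resulting ring A oxocarbenium ion at C4 is capped by methanol. The closest known reaction type is the Lewis-acid-promoted acetal–enol ether (Mukaiyama–Prins) cyclisation of cis-2-aryl-3-hydroxymethyl-2,3-dihydrofurans with aryl aldehyde dimethyl acetals, which is known to deliver endo,endo-2,6-diaryl furofuran acetals. Ring B closes in a 5-(enolexo)-endo-trig mode, the C=O+ bond lying inside the new ring and the nucleophilic C4=C5 bond outside it. C5 is set by the tether, because C6 can only reach the face of ring A that carries C8 (cis ring fusion); C6 should be set kinetically by a compact transition state in which the aryl group of the (E)-oxocarbenium ion lies over ring A, leaving H-6 cis to H-5; C4 forms as an anomeric mixture that step 13 erases. The step is stereoconvergent, since both epimers of 18 ionise to the same cation, and it needs kinetic control against ring opening at the benzylic C–O bonds, which the low temperature, the catalytic acid and the electron-poor pivaloyloxy para substituents on both guaiacyl rings should secure.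

Step 13
Reactants: 19 furofuranyl methyl acetal
Product: 20 ethyl (2S,3R)-7-methoxy-5-{(1S,2S,5S,6S)-2-[3-methoxy-4-(pivaloyloxy)phenyl]-3,7-dioxabicyclo[3.3.0]octan-6-yl}-2-[3-methoxy-4-(pivaloyloxy)phenyl]-2,3-dihydro-1-benzofuran-3-carboxylate
Conditions: Et3SiH (5 equiv), TMSOTf (0.3 equiv), CH2Cl2, -78 to -50 °C
Reagents that add atoms: none
Why: Ionic hydrogenation of the cyclic acetal (ionisation at C4, hydride transfer from the silane) should turn C4 into a methylene group, so both anomers converge and no stereocentre is formed, while the much less easily ionised benzylic ethers stay closed at this temperature.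

Step 14
Reactants: 20 protected furofuran ester
Product: 21 target 4-[(1S,2S,5S,6S)-6-{(2S,3S)-2-(4-hydroxy-3-methoxyphenyl)-3-(hydroxymethyl)-7-methoxy-2,3-dihydro-1-benzofuran-5-yl}-3,7-dioxabicyclo[3.3.0]octan-2-yl]-2-methoxyphenol
Conditions: LiAlH4, THF, -20 to 0 °C; aq. potassium sodium tartrate
Reagents that add atoms: none
Why: Hydride reduction should convert the ethyl ester into the primary alcohol faster than it can epimerise and cleave both aryl pivalates in the same operation, with a neutral work-up that avoids acid at the para-hydroxybenzylic ethers.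

**Compound list**
1 | vanillin (4-hydroxy-3-methoxybenzaldehyde) | O=Cc1ccc(O)c(OC)c1 | starting material
2 | 4-formyl-2-methoxyphenyl 2,2-dimethylpropanoate (vanillin pivalate) | O=Cc1ccc(OC(=O)C(C)(C)C)c(OC)c1 | intermediate
3 | (4S)-4-benzyl-1,3-oxazolidin-2-one | O=C1OC[C@H](Cc2ccccc2)N1 | starting material
4 | pent-4-enoyl chloride | C=CCCC(Cl)=O | starting material
5 | (4S)-4-benzyl-3-(pent-4-enoyl)-1,3-oxazolidin-2-one | C=CCCC(=O)N1[C@@H](Cc2ccccc2)COC1=O | intermediate
6 | 4-[(1S,2R)-2-{[(4S)-4-benzyl-2-oxo-1,3-oxazolidin-3-yl]carbonyl}-1-(trimethylsilyloxy)pent-4-en-1-yl]-2-methoxyphenyl 2,2-dimethylpropanoate (not isolated) | C=CC[C@@H](C(=O)N1[C@@H](Cc2ccccc2)COC1=O)[C@H](O[Si](C)(C)C)c1ccc(OC(=O)C(C)(C)C)c(OC)c1 | intermediate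
7 | 4-[(1S,2R)-2-{[(4S)-4-benzyl-2-oxo-1,3-oxazolidin-3-yl]carbonyl}-1-hydroxypent-4-en-1-yl]-2-methoxyphenyl 2,2-dimethylpropanoate (anti-aldol adduct) | C=CC[C@@H](C(=O)N1[C@@H](Cc2ccccc2)COC1=O)[C@H](O)c1ccc(OC(=O)C(C)(C)C)c(OC)c1 | intermediate
8 | 4-[(2S,3R,5RS)-3-{[(4S)-4-benzyl-2-oxo-1,3-oxazolidin-3-yl]carbonyl}-5-hydroxyoxolan-2-yl]-2-methoxyphenyl 2,2-dimethylpropanoate (2,3-cis lactol, both anomers) | OC1C[C@@H](C(=O)N2[C@@H](Cc3ccccc3)COC2=O)[C@@H](c2ccc(OC(=O)C(C)(C)C)c(OC)c2)O1 | intermediate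
9 | 4-[(2S,3R)-3-{[(4S)-4-benzyl-2-oxo-1,3-oxazolidin-3-yl]carbonyl}-2,3-dihydrofuran-2-yl]-2-methoxyphenyl 2,2-dimethylpropanoate (2,3-cis) | C1=C[C@@H](C(=O)N2[C@@H](Cc3ccccc3)COC2=O)[C@@H](c2ccc(OC(=O)C(C)(C)C)c(OC)c2)O1 | intermediate
10 | 4-[(2S,3S)-3-(hydroxymethyl)-2,3-dihydrofuran-2-yl]-2-methoxyphenyl 2,2-dimethylpropanoate (2,3-cis; fragment 1) | C1=C[C@@H](CO)[C@@H](c2ccc(OC(=O)C(C)(C)C)c(OC)c2)O1 | intermediate
11 | 4-(hydroxymethyl)-2-methoxyphenyl 2,2-dimethylpropanoate | OCc1ccc(OC(=O)C(C)(C)C)c(OC)c1 | intermediate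
12 | 5-iodovanillin (4-hydroxy-3-iodo-5-methoxybenzaldehyde) | O=Cc1cc(I)c(O)c(OC)c1 | starting material
13 | 4-[(4-formyl-2-iodo-6-methoxyphenoxy)methyl]-2-methoxyphenyl 2,2-dimethylpropanoate | O=Cc1cc(I)c(OCc2ccc(OC(=O)C(C)(C)C)c(OC)c2)c(OC)c1 | intermediate
14 | 4-{[4-(dimethoxymethyl)-2-iodo-6-methoxyphenoxy]methyl}-2-methoxyphenyl 2,2-dimethylpropanoate | COC(OC)c1cc(I)c(OCc2ccc(OC(=O)C(C)(C)C)c(OC)c2)c(OC)c1 | intermediate
15 | ethyl diazoacetate | CCOC(=O)C=[N+]=[N-] | starting material
16 | ethyl 2-diazo-2-[5-(dimethoxymethyl)-3-methoxy-2-({3-methoxy-4-[(2,2-dimethylpropanoyl)oxy]phenyl}methoxy)phenyl]acetate | CCOC(=O)C(=[N+]=[N-])c1cc(C(OC)OC)cc(OC)c1OCc1ccc(OC(=O)C(C)(C)C)c(OC)c1 | intermediate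
17 | ethyl (2S,3R)-5-(dimethoxymethyl)-7-methoxy-2-{3-methoxy-4-[(2,2-dimethylpropanoyl)oxy]phenyl}-2,3-dihydro-1-benzofuran-3-carboxylate (2,3-cis; fragment 2) | COC(OC)c1cc(OC)c2c(c1)[C@@H](C(=O)OCC)[C@@H](c1ccc(OC(=O)C(C)(C)C)c(OC)c1)O2 | intermediate
18 | ethyl (2S,3R)-7-methoxy-5-[methoxy({(2S,3S)-2-[3-methoxy-4-(pivaloyloxy)phenyl]-2,3-dihydrofuran-3-yl}methoxy)methyl]-2-[3-methoxy-4-(pivaloyloxy)phenyl]-2,3-dihydro-1-benzofuran-3-carboxylate (mixed acetal, both epimers at the acetal carbon; not isolated) | C1=C[C@@H](COC(OC)c2cc(OC)c3c(c2)[C@@H](C(=O)OCC)[C@@H](c2ccc(OC(=O)C(C)(C)C)c(OC)c2)O3)[C@@H](c2ccc(OC(=O)C(C)(C)C)c(OC)c2)O1 | intermediate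
19 | ethyl (2S,3R)-7-methoxy-5-{(1S,2S,4RS,5R,6S)-4-methoxy-2-[3-methoxy-4-(pivaloyloxy)phenyl]-3,7-dioxabicyclo[3.3.0]octan-6-yl}-2-[3-methoxy-4-(pivaloyloxy)phenyl]-2,3-dihydro-1-benzofuran-3-carboxylate (all-cis H-1/H-2/H-5/H-6; both C4 anomers) | COc1cc([C@H]2OC(OC)[C@@H]3[C@H]2CO[C@@H]3c2cc(OC)c3c(c2)[C@@H](C(=O)OCC)[C@@H](c2ccc(OC(=O)C(C)(C)C)c(OC)c2)O3)ccc1OC(=O)C(C)(C)C | intermediate
20 | ethyl (2S,3R)-7-methoxy-5-{(1S,2S,5S,6S)-2-[3-methoxy-4-(pivaloyloxy)phenyl]-3,7-dioxabicyclo[3.3.0]octan-6-yl}-2-[3-methoxy-4-(pivaloyloxy)phenyl]-2,3-dihydro-1-benzofuran-3-carboxylate | COc1cc([C@H]2OC[C@@H]3[C@H]2CO[C@@H]3c2cc(OC)c3c(c2)[C@@H](C(=O)OCC)[C@@H](c2ccc(OC(=O)C(C)(C)C)c(OC)c2)O3)ccc1OC(=O)C(C)(C)C | intermediate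
21 | 4-[(1S,2S,5S,6S)-6-{(2S,3S)-2-(4-hydroxy-3-methoxyphenyl)-3-(hydroxymethyl)-7-methoxy-2,3-dihydro-1-benzofuran-5-yl}-3,7-dioxabicyclo[3.3.0]octan-2-yl]-2-methoxyphenol | COc1cc([C@H]2OC[C@@H]3[C@H]2CO[C@@H]3c2cc(OC)c3c(c2)[C@@H](CO)[C@@H](c2ccc(O)c(OC)c2)O3)ccc1O | target

**Step count**
Total: 14 steps. Longest linear sequence: 9 steps (steps 1, 7, 8, 9, 10, 11, 12, 13, 14).

**Steps most likely to fail**

Step 12. Kinetic control may be lost through acid-induced ring opening at the benzylic C–O bonds (C6 of the new ring, C2 of the cis-benzofuran in 17), which would drift the product toward exo isomers. Alternatively, the hindered, fully functionalised acetal may exchange so slowly that methanol adds to the enol ether instead. The fallback sets out from 10 and 14 and comes back at 20; it builds the benzofuran after the furofuran. The same cyclisation is run with the simple, achiral acetal 14, which carries neither an acid-labile benzofuran nor an epimerisable ester, and should give the iodoaryl furofuranyl methyl acetal F1. Et3SiH with catalytic TMSOTf at -78 °C should then give the iodoaryl furofuran F2. Pd(PPh3)4, Ag2CO3, Et3N and ethyl diazoacetate 15 should convert it into the furofuranyl aryldiazoacetate F3. Rh2(R-PTTL)4 in toluene at -60 °C then closes the cis-benzofuran under neutral conditions by catalyst-controlled C–H insertion, which should give 20.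

Step 5. The C3 centre of the dihydrofuran (alpha to the imide carbonyl and allylic to the new enol ether) may epimerise, or the double bond may migrate into conjugation under the amine base. The fallback sets out from 7 and comes back at 10; it removes the carbonyl group before the enol ether exists. NaBH4 in THF/H2O on 7 should give the diol F4. TBSCl and imidazole should silylate the primary hydroxyl selectively to the silyl ether F5. OsO4/NaIO4 should give the silyloxymethyl lactol F6. MsCl/Et3N should give the dihydrofuran silyl ether F7, which has no acidic C3 hydrogen. TBAF buffered with AcOH should then give 10.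

Step 10. The aryldiazoacetate may decompose on palladium (carbene formation and dimerisation), or the coupling may be slow next to the ortho benzyloxy group. The fallback sets out from 14 and comes back at 16; it separates C–C bond formation from diazo installation. Negishi-type coupling of 14 with the Reformatsky reagent BrZnCH2CO2Et (Pd2(dba)3, XPhos, THF, rt) should give the arylacetate F8. Diazo transfer with p-acetamidobenzenesulfonyl azide and DBU in MeCN should then give 16.

**Further compounds**
F1 | step 12 | 4-[(1S,2S,4RS,5R,6S)-6-(3-iodo-5-methoxy-4-{[3-methoxy-4-(pivaloyloxy)phenyl]methoxy}phenyl)-4-methoxy-3,7-dioxabicyclo[3.3.0]octan-2-yl]-2-methoxyphenyl 2,2-dimethylpropanoate | COc1cc([C@H]2OC(OC)[C@@H]3[C@H]2CO[C@@H]3c2cc(I)c(OCc3ccc(OC(=O)C(C)(C)C)c(OC)c3)c(OC)c2)ccc1OC(=O)C(C)(C)C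
F2 | step 12 | 4-[(1S,2S,5S,6S)-6-(3-iodo-5-methoxy-4-{[3-methoxy-4-(pivaloyloxy)phenyl]methoxy}phenyl)-3,7-dioxabicyclo[3.3.0]octan-2-yl]-2-methoxyphenyl 2,2-dimethylpropanoate | COc1cc([C@H]2OC[C@@H]3[C@H]2CO[C@@H]3c2cc(I)c(OCc3ccc(OC(=O)C(C)(C)C)c(OC)c3)c(OC)c2)ccc1OC(=O)C(C)(C)C
F3 | step 12 | ethyl 2-diazo-2-[3-methoxy-2-{[3-methoxy-4-(pivaloyloxy)phenyl]methoxy}-5-{(1S,2S,5S,6S)-2-[3-methoxy-4-(pivaloyloxy)phenyl]-3,7-dioxabicyclo[3.3.0]octan-6-yl}phenyl]acetate | COc1cc([C@H]2OC[C@@H]3[C@H]2CO[C@@H]3c2cc(C(=[N+]=[N-])C(=O)OCC)c(OCc3ccc(OC(=O)C(C)(C)C)c(OC)c3)c(OC)c2)ccc1OC(=O)C(C)(C)C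
F4 | step 5 | 4-[(1S,2S)-1-hydroxy-2-(hydroxymethyl)pent-4-en-1-yl]-2-methoxyphenyl 2,2-dimethylpropanoate | C=CC[C@@H](CO)[C@H](O)c1ccc(OC(=O)C(C)(C)C)c(OC)c1
F5 | step 5 | 4-[(1S,2S)-2-{[tert-butyl(dimethyl)silyl]oxymethyl}-1-hydroxypent-4-en-1-yl]-2-methoxyphenyl 2,2-dimethylpropanoate | C=CC[C@@H](CO[Si](C)(C)C(C)(C)C)[C@H](O)c1ccc(OC(=O)C(C)(C)C)c(OC)c1
F6 | step 5 | 4-[(2S,3S,5RS)-3-{[tert-butyl(dimethyl)silyl]oxymethyl}-5-hydroxyoxolan-2-yl]-2-methoxyphenyl 2,2-dimethylpropanoate | OC1C[C@@H](CO[Si](C)(C)C(C)(C)C)[C@@H](c2ccc(OC(=O)C(C)(C)C)c(OC)c2)O1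
F7 | step 5 | 4-[(2S,3S)-3-{[tert-butyl(dimethyl)silyl]oxymethyl}-2,3-dihydrofuran-2-yl]-2-methoxyphenyl 2,2-dimethylpropanoate | C1=C[C@@H](CO[Si](C)(C)C(C)(C)C)[C@@H](c2ccc(OC(=O)C(C)(C)C)c(OC)c2)O1
F8 | step 10 | ethyl 2-[5-(dimethoxymethyl)-3-methoxy-2-({3-methoxy-4-[(2,2-dimethylpropanoyl)oxy]phenyl}methoxy)phenyl]acetate | CCOC(=O)Cc1cc(C(OC)OC)cc(OC)c1OCc1ccc(OC(=O)C(C)(C)C)c(OC)c1
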